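## Retrosynthetic overview

1. Both ring–CH2 bonds are cut. Each is made by a proline-mediated Knoevenagel-type aldol condensation of a hydroxyquinone enol carbon with a chain aldehyde, the alkylidene adduct being reduced in the same flask by a Hantzsch ester.
2. The (CH2)14 linker is a C14 dialdehyde with one end masked as a 1,3-dioxolane. It is built from 11-bromoundecan-1-ol and the Grignard reagent of 2-(2-bromoethyl)-1,3-dioxolane by Cu-catalysed coupling.
3. Both hydroxyquinone donors come from one arene, 2,4-dimethoxy-3-methylbenzene-1,5-diol (from 2,6-dimethoxytoluene). CAN gives the hydroxy-methoxy-methylquinone; BBr3 then air gives the dihydroxy-methylquinone.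
4. No ring is constructed: both six-membered rings are bought as the arene and unveiled as quinones before coupling. The methoxy ring is joined first, the acetal is opened, and the dihydroxy ring is joined last.

Assumption: the target has no stereocentre (it is achiral), so no stereocontrol is needed; the linker is read as an unbranched (CH2)14 chain and the quinones are drawn in the tautomer of the given SMILES.

## Route

Step 1
Reactants: 1 2,6-dimethoxytoluene
Product: 2 1,5-dibromo-2,4-dimethoxy-3-methylbenzene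
Conditions: NBS (2.1 equiv), MeCN, 0 °C to rt, dark
Reagents that add atoms: N-bromosuccinimide, O=C1CCC(=O)N1Br
Why: Electrophilic aromatic bromination goes twice at the two equivalent positions that are ortho to one methoxy group and para to the other, and the ionic conditions avoid benzylic bromination.

Step 2
Reactants: 2 1,5-dibromo-2,4-dimethoxy-3-methylbenzene
Product: 3 2,2'-(4,6-dimethoxy-5-methyl-1,3-phenylene)bis(4,4,5,5-tetramethyl-1,3,2-dioxaborolane)
Conditions: B2pin2 (2.6 equiv), PdCl2(dppf) (5 mol%), KOAc, 1,4-dioxane, 90 °C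
Reagents that add atoms: bis(pinacolato)diboron, CC1(C)OB(OC1(C)C)B1OC(C)(C)C(C)(C)O1
Why: Miyaura borylation turns both aryl C–Br bonds into C–B bonds at fixed positions, which sets up ipso oxygenation.

Step 3
Reactants: 3 2,2'-(4,6-dimethoxy-5-methyl-1,3-phenylene)bis(4,4,5,5-tetramethyl-1,3,2-dioxaborolane)
Product: 4 2,4-dimethoxy-3-methylbenzene-1,5-diol
Conditions: 30% H2O2, aq. NaOH, THF, 0 °C, N2; then Na2S2O3, 1 M HCl
Reagents that add atoms: hydrogen peroxide, OO
Why: Oxidation of the aryl boronates (1,2-aryl shift from boron to oxygen, then hydrolysis) is ipso-specific and gives the mirror-symmetric resorcinol.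

Step 4
Reactants: 4 2,4-dimethoxy-3-methylbenzene-1,5-diol
Product: 5 2-hydroxy-5-methoxy-6-methylcyclohexa-2,5-diene-1,4-dione
Conditions: CAN (2.1 equiv), MeCN/H2O 2:1, 0 °C, 10 min
Reagents that add atoms: water, O
Why: CAN oxidative demethylation of a para-methoxyphenol gives the para-quinone, and because 4 is symmetric both para-methoxyphenol pairs give the same quinone with the methoxy group next to the methyl group.

Step 5
Reactants: 4 2,4-dimethoxy-3-methylbenzene-1,5-diol
Product: 7 2,5-dihydroxy-3-methylcyclohexa-2,5-diene-1,4-dione, via 3-methylbenzene-1,2,4,5-tetrol 6 (not isolated)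
Conditions: BBr3 (5 equiv), CH2Cl2, −78 °C to rt; H2O; then air (O2), EtOAc/H2O, rt
Reagents that add atoms: none
Why: BBr3 cleaves both aryl methyl ethers and the resulting 1,2,4,5-tetrahydroxyarene autoxidises spontaneously to the 2,5-dihydroxy-1,4-benzoquinone.

Step 6
Reactants: 8 11-bromoundecan-1-ol
Product: 9 [(11-bromoundecyl)oxy](tert-butyl)dimethylsilane
Conditions: TBSCl (1.1 equiv), imidazole (2 equiv), DMF, rt
Reagents that add atoms: tert-butyldimethylsilyl chloride, CC(C)(C)[Si](C)(C)Cl
Why: Standard silylation masks the alcohol so that no Grignard reagent is wasted and no insoluble magnesium alkoxide forms in the next step.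

Step 7
Reactants: 9 [(11-bromoundecyl)oxy](tert-butyl)dimethylsilane; 10 2-(2-bromoethyl)-1,3-dioxolane
Product: 12 tert-butyl{[13-(1,3-dioxolan-2-yl)tridecyl]oxy}dimethylsilane, via [2-(1,3-dioxolan-2-yl)ethyl]magnesium bromide 11 (not isolated)
Conditions: 10 (1.5 equiv), Mg, THF, 25–30 °C; then 9, Li2CuCl4 (3 mol%), THF, −10 °C to rt
Reagents that add atoms: none
Why: Kochi copper-catalysed sp3–sp3 cross-coupling of a primary Grignard reagent with a primary bromide joins C11 and C3 into the C14 chain, and silyl ether and dioxolane are inert to it.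

Step 8
Reactants: 12 tert-butyl{[13-(1,3-dioxolan-2-yl)tridecyl]oxy}dimethylsilane
Product: 13 13-(1,3-dioxolan-2-yl)tridecan-1-ol
Conditions: TBAF (1.2 equiv), THF, rt
Reagents that add atoms: none
Why: Fluoride desilylation frees the primary alcohol without touching the acetal.

Step 9
Reactants: 13 13-(1,3-dioxolan-2-yl)tridecan-1-ol
Product: 14 13-(1,3-dioxolan-2-yl)tridecanal
Conditions: TEMPO (10 mol%), PhI(OAc)2 (1.1 equiv), CH2Cl2, rt
Reagents that add atoms: none
Why: TEMPO/PhI(OAc)2 oxidation stops at the aldehyde under anhydrous, weakly acidic conditions that leave the dioxolane intact.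

Step 10
Reactants: 5 2-hydroxy-5-methoxy-6-methylcyclohexa-2,5-diene-1,4-dione; 14 13-(1,3-dioxolan-2-yl)tridecanal
Product: 16 3-[13-(1,3-dioxolan-2-yl)tridecyl]-2-hydroxy-5-methoxy-6-methylcyclohexa-2,5-diene-1,4-dione, via alkylidene trione 15 (not isolated)
Conditions: L-proline (20 mol%), Hantzsch ester (1.1 equiv), 14 (1.1 equiv), CH2Cl2, rt; work-up in air
Reagents that add atoms: none
Why: The only enolic C–H of the vinylogous acid 5 adds to the aldehyde in a Knoevenagel-type aldol condensation, and the alkylidene trione is reduced at once by conjugate hydride transfer from the Hantzsch ester (three-component reductive alkylation), so no bis-adduct forms and no stereocentre arises.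

Step 11
Reactants: 16 3-[13-(1,3-dioxolan-2-yl)tridecyl]-2-hydroxy-5-methoxy-6-methylcyclohexa-2,5-diene-1,4-dione
Product: 17 14-(2-hydroxy-5-methoxy-4-methyl-3,6-dioxocyclohexa-1,4-dien-1-yl)tetradecanal
Conditions: 2 M HCl, THF, rt
Reagents that add atoms: water, O
Why: Mild acid hydrolysis of the dioxolane frees the second aldehyde, and the fully substituted methoxy-hydroxyquinone survives dilute acid at room temperature.

Step 12
Reactants: 17 14-(2-hydroxy-5-methoxy-4-methyl-3,6-dioxocyclohexa-1,4-dien-1-yl)tetradecanal; 7 2,5-dihydroxy-3-methylcyclohexa-2,5-diene-1,4-dione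
Product: 19 2,5-dihydroxy-3-[14-(2-hydroxy-5-methoxy-4-methyl-3,6-dioxocyclohexa-1,4-dien-1-yl)tetradecyl]-6-methylcyclohexa-2,5-diene-1,4-dione, via alkylidene trione 18 (not isolated)
Conditions: 7 (1.2 equiv), L-proline (20 mol%), Hantzsch ester (1.1 equiv), CH2Cl2/EtOH 4:1, rt; work-up in air, crystallisation
Reagents that add atoms: none
Why: The same Knoevenagel-type aldol condensation and in situ Hantzsch reduction attaches the dihydroxyquinone through its single free enol carbon, the ring already in 17 has no C–H left to react, and the achiral target results.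

## Compound list

1 | 2,6-dimethoxytoluene (1,3-dimethoxy-2-methylbenzene) | COc1cccc(OC)c1C | starting material
2 | 1,5-dibromo-2,4-dimethoxy-3-methylbenzene | COc1c(Br)cc(Br)c(OC)c1C | intermediate
3 | 2,2'-(4,6-dimethoxy-5-methyl-1,3-phenylene)bis(4,4,5,5-tetramethyl-1,3,2-dioxaborolane) | COc1c(B2OC(C)(C)C(C)(C)O2)cc(B2OC(C)(C)C(C)(C)O2)c(OC)c1C | intermediate
4 | 2,4-dimethoxy-3-methylbenzene-1,5-diol | COc1c(O)cc(O)c(OC)c1C | intermediate
5 | 2-hydroxy-5-methoxy-6-methylcyclohexa-2,5-diene-1,4-dione | COC1=C(C)C(=O)C(O)=CC1=O | intermediate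
6 | 3-methylbenzene-1,2,4,5-tetrol (not isolated) | Cc1c(O)c(O)cc(O)c1O | intermediate
7 | 2,5-dihydroxy-3-methylcyclohexa-2,5-diene-1,4-dione | CC1=C(O)C(=O)C=C(O)C1=O | intermediate
8 | 11-bromoundecan-1-ol | OCCCCCCCCCCCBr | starting material
9 | [(11-bromoundecyl)oxy](tert-butyl)dimethylsilane | CC(C)(C)[Si](C)(C)OCCCCCCCCCCCBr | intermediate
10 | 2-(2-bromoethyl)-1,3-dioxolane | BrCCC1OCCO1 | starting material
11 | [2-(1,3-dioxolan-2-yl)ethyl]magnesium bromide (not isolated) | Br[Mg]CCC1OCCO1 | intermediate
12 | tert-butyl{[13-(1,3-dioxolan-2-yl)tridecyl]oxy}dimethylsilane | CC(C)(C)[Si](C)(C)OCCCCCCCCCCCCCC1OCCO1 | intermediate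
13 | 13-(1,3-dioxolan-2-yl)tridecan-1-ol | OCCCCCCCCCCCCCC1OCCO1 | intermediate
14 | 13-(1,3-dioxolan-2-yl)tridecanal | O=CCCCCCCCCCCCCC1OCCO1 | intermediate
15 | 3-[13-(1,3-dioxolan-2-yl)tridecylidene]-5-methoxy-6-methylcyclohex-5-ene-1,2,4-trione (not isolated; exocyclic C=C geometry undefined) | COC1=C(C)C(=O)C(=O)C(=CCCCCCCCCCCCCC2OCCO2)C1=O | intermediate
16 | 3-[13-(1,3-dioxolan-2-yl)tridecyl]-2-hydroxy-5-methoxy-6-methylcyclohexa-2,5-diene-1,4-dione | COC1=C(C)C(=O)C(O)=C(CCCCCCCCCCCCCC2OCCO2)C1=O | intermediate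
17 | 14-(2-hydroxy-5-methoxy-4-methyl-3,6-dioxocyclohexa-1,4-dien-1-yl)tetradecanal | COC1=C(C)C(=O)C(O)=C(CCCCCCCCCCCCCC=O)C1=O | intermediate
18 | 5-hydroxy-3-[14-(2-hydroxy-5-methoxy-4-methyl-3,6-dioxocyclohexa-1,4-dien-1-yl)tetradecylidene]-6-methylcyclohex-5-ene-1,2,4-trione (not isolated; exocyclic C=C geometry undefined) | CC1=C(O)C(=O)C(=CCCCCCCCCCCCCCC2=C(O)C(=O)C(C)=C(OC)C2=O)C(=O)C1=O | intermediate
19 | 2,5-dihydroxy-3-[14-(2-hydroxy-5-methoxy-4-methyl-3,6-dioxocyclohexa-1,4-dien-1-yl)tetradecyl]-6-methylcyclohexa-2,5-diene-1,4-dione (achiral) | COC1=C(C)C(=O)C(O)=C(CCCCCCCCCCCCCCC2=C(O)C(=O)C(C)=C(O)C2=O)C1=O | target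

## Step count and risk

Total step count: 12.

Longest linear sequence: 7 steps (8 → 9 → 12 → 13 → 14 → 16 → 17 → 19, steps 6–12; the arene line 1 → 2 → 3 → 4 → 5 → 16 → 17 → 19 is equally long).

Steps most likely to fail:

Step 12. The donor 7 is strongly acidic and poorly soluble, and the Hantzsch ester may fail to intercept alkylidene trione 18 cleanly (bis-adducts, quinone reduction). The fallback separates condensation and reduction. It sets out from 7 and 17: heating them with thiophenol in EtOH/H2O at 60 °C without amine gives, by Knoevenagel condensation and thia-Michael trapping, racemic 2,5-dihydroxy-3-[14-(2-hydroxy-5-methoxy-4-methyl-3,6-dioxocyclohexa-1,4-dien-1-yl)-1-(phenylsulfanyl)tetradecyl]-6-methylcyclohexa-2,5-diene-1,4-dione F7. Raney nickel in EtOH then cleaves the C–S bond; the quinones are reduced on the way and re-oxidised by air on work-up. The fallback comes back to the route at 19.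

Step 10. Proline could attack the methoxyquinone of 5, the Hantzsch ester could reduce 5, or the dioxolane could suffer from the acidic donor. The fallback makes the same C–C bond at the arene oxidation level by a phenolic Mannich reaction. It sets out from 4 and 14: with morpholine in EtOH at 60 °C they give, at the only free ring position, racemic 6-[13-(1,3-dioxolan-2-yl)-1-(morpholin-4-yl)tridecyl]-2,4-dimethoxy-3-methylbenzene-1,5-diol F5. NaBH4 in refluxing EtOH (elimination to the ortho-quinone methide, then hydride addition) removes the amine to give 6-[13-(1,3-dioxolan-2-yl)tridecyl]-2,4-dimethoxy-3-methylbenzene-1,5-diol F6. PhI(OAc)2 in MeCN/H2O at 0 °C then performs the oxidative demethylation; both para-methoxyphenol pairs give the same quinone. The fallback comes back to the route at 16.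

Step 4. CAN may over-oxidise or couple the electron-rich resorcinol 4, which has a free nucleophilic position. The fallback never makes a free resorcinol and sets out from 1. Vilsmeier formylation (POCl3, DMF) gives 2,4-dimethoxy-3-methylbenzaldehyde F1. Dakin-type Baeyer–Villiger oxidation (mCPBA, CH2Cl2; then aq. NaOH, then HCl) gives 2,4-dimethoxy-3-methylphenol F2. CAN in MeCN/H2O gives 2-methoxy-3-methylcyclohexa-2,5-diene-1,4-dione F3. Thiele–Winter acetoxylation (Ac2O, cat. H2SO4) adds acetate at C-5, β to the ketone-like carbonyl that the methoxy group does not deactivate, to give 5-methoxy-6-methylbenzene-1,2,4-triyl triacetate F4. The methyl group directs weakly the other way, so some regioisomer is possible. Methanolysis (HCl, MeOH, N2) and oxidation with aq. FeCl3 bring the fallback back to the route at 5; compound 7 is still made from 4 by step 5.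

## Further compounds

F1 | step 4 | 2,4-dimethoxy-3-methylbenzaldehyde | COc1ccc(C=O)c(OC)c1C
F2 | step 4 | 2,4-dimethoxy-3-methylphenol | COc1ccc(O)c(OC)c1C
F3 | step 4 | 2-methoxy-3-methylcyclohexa-2,5-diene-1,4-dione | COC1=C(C)C(=O)C=CC1=O
F4 | step 4 | 5-methoxy-6-methylbenzene-1,2,4-triyl triacetate | CC(=O)Oc1cc(OC(C)=O)c(OC)c(C)c1OC(C)=O
F5 | step 10 | 6-[13-(1,3-dioxolan-2-yl)-1-(morpholin-4-yl)tridecyl]-2,4-dimethoxy-3-methylbenzene-1,5-diol (racemic) | COc1c(O)c(C(CCCCCCCCCCCCC2OCCO2)N3CCOCC3)c(O)c(OC)c1C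
F6 | step 10 | 6-[13-(1,3-dioxolan-2-yl)tridecyl]-2,4-dimethoxy-3-methylbenzene-1,5-diol | COc1c(O)c(CCCCCCCCCCCCCC2OCCO2)c(O)c(OC)c1C
F7 | step 12 | 2,5-dihydroxy-3-[14-(2-hydroxy-5-methoxy-4-methyl-3,6-dioxocyclohexa-1,4-dien-1-yl)-1-(phenylsulfanyl)tetradecyl]-6-methylcyclohexa-2,5-diene-1,4-dione (racemic) | COC1=C(C)C(=O)C(O)=C(CCCCCCCCCCCCCC(Sc3ccccc3)C2=C(O)C(=O)C(C)=C(O)C2=O)C1=O
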